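**Plan**

- Retrosynthetic cuts, in order: the C1–H and C2–H bonds of the indane together with six O–benzyl bonds; the C7a–C1 bond (with the C1=C2 unsaturation and the diazo group on C1); the aroyl C–aryl bond; last the C2–C3 bond and the aryl-ester C–O bond of a seven-membered lactone.
- Enabling feature: C1 lies between ring-A carbon C7a and the aroyl C=O, so it can be the carbene carbon of an α-diazo ketone. C7a is meta to both ring-A oxygens (the third position of a phloroglucinol), so it can enter as a phenol oxygen, hold the chain as a lactone, and leave as a triflate.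
- Forward order: benzoxepinone ring (temporary) by carbene-catalysed (4+3) annulation; lactone opened to the aryl ketone; phenol to triflate and CH2 to C=N2; five-membered ring closed by palladium carbene insertion; hydrogenation.
- Stereochemistry: C3 from the chiral carbene catalyst in the annulation; C1 and C2 from syn addition of H2 to the indene face opposite the C3 aryl group. The C2 centre of the early intermediates is erased in the key step, so its sense does not matter.

Key step: step 9

Remark: the SMILES is read as the all-cis (1R,2R,3R) indane (aroyl, 3,5-dihydroxyphenyl and 4-hydroxyphenyl on one face); this arrangement is base-labile at C1, so benzyl ethers and a neutral last step are used. Bn = benzyl.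

**Step 1**
Reactants: 1 2,4,6-trihydroxybenzaldehyde
Product: 2 2,4-bis(benzyloxy)-6-hydroxybenzaldehyde
Conditions: BnBr (2.05 equiv), K2CO3 (2.2 equiv), DMF, 0 °C to rt
Reagents that add atoms: benzyl bromide, BrCc1ccccc1
Why: Williamson etherification; the phenol hydrogen-bonded to the formyl group is the least nucleophilic, so two equivalents of BnBr should alkylate the 4-OH and one 2-OH and leave the chelated OH free.

**Step 2**
Reactants: 2 2,4-bis(benzyloxy)-6-hydroxybenzaldehyde; 3 4-(benzyloxy)phenylmagnesium bromide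
Product: 4 3,5-bis(benzyloxy)-2-{[4-(benzyloxy)phenyl](hydroxy)methyl}phenol (racemic)
Conditions: 3 (2.5 equiv), THF, 0 °C to rt; aq. NH4Cl; crude material used directly
Reagents that add atoms: none
Why: Grignard 1,2-addition to the aldehyde after the first equivalent has deprotonated the phenol; the carbinol centre is racemic and is destroyed in step 5.

**Step 3**
Reactants: 4 3,5-bis(benzyloxy)-2-{[4-(benzyloxy)phenyl](hydroxy)methyl}phenol
Product: 5 3,5-bis(benzyloxy)-2-{[4-(benzyloxy)phenyl](4-methylbenzenesulfonyl)methyl}phenol (racemic)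
Conditions: sodium p-toluenesulfinate (2 equiv), HCO2H, CH2Cl2–H2O, rt
Reagents that add atoms: sodium p-toluenesulfinate, Cc1ccc(cc1)S(=O)[O-].[Na+]
Why: acid ionises the very electron-rich benzhydrol (SN1 through the o-quinone methide/benzhydryl cation) and the sulfinate is S-alkylated, which stores the quinone methide as a stable sulfone.

**Step 4**
Reactants: 6 3,5-bis(benzyloxy)benzaldehyde; 7 (triphenylphosphoranylidene)acetaldehyde
Product: 8 (E)-3-[3,5-bis(benzyloxy)phenyl]prop-2-enal
Conditions: toluene, 80 °C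
Reagents that add atoms: none
Why: Wittig olefination with a stabilised formyl ylide should give the (E)-enal.

**Step 5**
Reactants: 5 sulfone; 8 (E)-3-[3,5-bis(benzyloxy)phenyl]prop-2-enal
Product: 10 (4S,5R)-6,8-bis(benzyloxy)-4-[3,5-bis(benzyloxy)phenyl]-5-[4-(benzyloxy)phenyl]-4,5-dihydro-1-benzoxepin-2(3H)-one, via o-quinone methide 9 (not isolated)
Conditions: aminoindanol-derived N-mesityl triazolium tetrafluoroborate (2-mesityl-5a,10b-dihydro-4H,6H-indeno[2,1-b][1,2,4]triazolo[4,3-d][1,4]oxazin-2-ium BF4, 10 mol %, the enantiomer that leads to the 5R lactone), Cs2CO3 (1.3 equiv), 4 Å sieves, THF, 0 °C to rt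
Reagents that add atoms: none
Why: carbonate expels sulfinate (E1cB) to release 9; carbene and enal form a homoenolate (Breslow intermediate) whose β-carbon adds to the methide carbon, and the acyl azolium then acylates the phenoxide (carbene-catalysed formal (4+3) annulation). The chiral carbene shields one face and should set the benzhydryl carbon C5 as R, with C4 expected mainly cis; a trans isomer converges at step 9.

**Step 6**
Reactants: 10 benzoxepinone; 3 4-(benzyloxy)phenylmagnesium bromide
Product: 12 (3S,4R)-4-[2,4-bis(benzyloxy)-6-hydroxyphenyl]-3-[3,5-bis(benzyloxy)phenyl]-1,4-bis[4-(benzyloxy)phenyl]butan-1-one, via Weinreb amide 11 (not isolated)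
Conditions: MeNH(OMe)·HCl (1.5 equiv), iPrMgCl (3.0 equiv), THF, −20 °C; then 3 (3 equiv), 0 °C to rt; aq. NH4Cl
Reagents that add atoms: N,O-dimethylhydroxylamine hydrochloride, CNOC.Cl (its atoms stay in 11 only)
Why: the magnesium amide opens the aryl ester to the N-methoxy-N-methylamide, whose chelated adduct with the Grignard reagent collapses to the ketone only on work-up (Weinreb ketone synthesis), so no tertiary alcohol should form; neither stereocentre is α to a carbonyl.

**Step 7**
Reactants: 12 keto phenol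
Product: 13 3,5-bis(benzyloxy)-2-{(1R,2S)-2-[3,5-bis(benzyloxy)phenyl]-1,4-bis[4-(benzyloxy)phenyl]-4-oxobutyl}phenyl trifluoromethanesulfonate
Conditions: PhNTf2 (1.3 equiv), Cs2CO3 (1.5 equiv), DMF, 0 °C to rt
Reagents that add atoms: N-phenylbis(trifluoromethanesulfonimide), O=S(=O)(N(c1ccccc1)S(=O)(=O)C(F)(F)F)C(F)(F)F
Why: O-sulfonylation of the phenoxide with a mild triflyl donor; carbonate does not enolise the ketone.

**Step 8**
Reactants: 13 aryl triflate ketone
Product: 15 3,5-bis(benzyloxy)-2-{(1R,2S)-2-[3,5-bis(benzyloxy)phenyl]-1,4-bis[4-(benzyloxy)phenyl]-3-diazo-4-oxobutyl}phenyl trifluoromethanesulfonate, via trifluoroacetyl ketone 14 (not isolated)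
Conditions: LiN(SiMe3)2 (1.1 equiv), THF, −78 °C; CF3CO2CH2CF3 (1.2 equiv); dilute HCl work-up; then 4-acetamidobenzenesulfonyl azide (1.5 equiv), Et3N (1.5 equiv), H2O (1 equiv), MeCN, rt
Reagents that add atoms: 2,2,2-trifluoroethyl trifluoroacetate, O=C(OCC(F)(F)F)C(F)(F)F (its atoms stay in 14 only); 4-acetamidobenzenesulfonyl azide, CC(=O)Nc1ccc(cc1)S(=O)(=O)N=[N+]=[N-]
Why: Claisen trifluoroacetylation of the only possible enolate activates the CH2 group, and Regitz-type deacylative diazo transfer should then give the α-diazo ketone with loss of the N-sulfonyl trifluoroacetamide.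

**Step 9**
Reactants: 15 α-diazo ketone aryl triflate
Product: 16 {(1S)-5,7-bis(benzyloxy)-2-[3,5-bis(benzyloxy)phenyl]-1-[4-(benzyloxy)phenyl]-1H-inden-3-yl}[4-(benzyloxy)phenyl]methanone
Conditions: Pd2(dba)3 (2.5 mol %), XPhos (10 mol %), 2,6-di-tert-butyl-4-methylpyridine (1.5 equiv), toluene (0.02 M), 50 °C; filtration through a short silica pad, used at once
Reagents that add atoms: none
Why: Zerovalent palladium inserts into the C–OTf bond of ring A, the cationic arylpalladium takes up the diazo carbon with loss of N2 to give a chelated palladium carbene, 1,1-migratory insertion moves the ring-A carbon from palladium to the carbene carbon (the C7a–C1 bond of the target, C3a–C3 of 16) and leaves a palladium enolate, and syn β-hydride elimination followed by transfer of TfOH to the hindered pyridine gives the enone and returns the catalyst. The closest known reaction type is the palladium-catalysed carbene migratory-insertion cross-coupling of aryl halides or sulfonates with diazo carbonyl compounds and N-tosylhydrazones, which likewise ends in β-hydride elimination to an alkene. The five-membered carbocycle closes by contraction of a six-membered palladacycle (aryl shift from palladium to carbon), not by attack on a π bond, so no endo/exo constraint applies. No stereocentre is made: the centre bearing the 3,5-bis(benzyloxy)phenyl group becomes sp2 (so the diastereomer ratio of 10 is irrelevant) and the diarylmethine carbon, which is γ to palladium, is not touched. The site of ring closure is fixed by the triflate on the former lactone-oxygen carbon (meta to both benzyloxy groups and not reachable by electrophilic substitution), and the direction of β-hydride elimination is fixed because the other neighbour of the palladium-bearing carbon is the carbonyl carbon. The competing processes are 1,2-hydrogen shift of the carbene and base-mediated racemisation of the acidic indene C1–H; the intramolecular insertion and the weak, hindered, non-nucleophilic base are chosen against them.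

**Step 10**
Reactants: 16 indenyl ketone
Product: 18 [(1R,2R,3R)-2-(3,5-dihydroxyphenyl)-4,6-dihydroxy-3-(4-hydroxyphenyl)-2,3-dihydro-1H-inden-1-yl](4-hydroxyphenyl)methanone, via hexaphenolic indenyl ketone 17 (not isolated)
Conditions: H2 (1 to 4 atm), 10% Pd/C, EtOAc–MeOH, rt; reaction stopped as soon as the alkene is consumed
Reagents that add atoms: none
Why: heterogeneous hydrogenation; O-benzyl hydrogenolysis is expected to run ahead of saturation of the hindered tetrasubstituted enone, and H2 should then add syn to the indene face opposite the C1 aryl group (indene numbering), which places all three substituents cis (1R,2R,3R) while the neutral medium spares the epimerisable C1 centre.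

**Compound list**

1 | 2,4,6-trihydroxybenzaldehyde | O=Cc1c(O)cc(O)cc1O | starting material
2 | 2,4-bis(benzyloxy)-6-hydroxybenzaldehyde | O=Cc1c(O)cc(OCc2ccccc2)cc1OCc1ccccc1 | intermediate
3 | 4-(benzyloxy)phenylmagnesium bromide | Br[Mg]c1ccc(OCc2ccccc2)cc1 | starting material
4 | 3,5-bis(benzyloxy)-2-{[4-(benzyloxy)phenyl](hydroxy)methyl}phenol (racemic) | OC(c1ccc(OCc2ccccc2)cc1)c1c(O)cc(OCc2ccccc2)cc1OCc1ccccc1 | intermediate
5 | 3,5-bis(benzyloxy)-2-{[4-(benzyloxy)phenyl](4-methylbenzenesulfonyl)methyl}phenol (racemic) | Cc1ccc(cc1)S(=O)(=O)C(c1ccc(OCc2ccccc2)cc1)c1c(O)cc(OCc2ccccc2)cc1OCc1ccccc1 | intermediate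
6 | 3,5-bis(benzyloxy)benzaldehyde | O=Cc1cc(OCc2ccccc2)cc(OCc2ccccc2)c1 | starting material
7 | (triphenylphosphoranylidene)acetaldehyde | O=CC=P(c1ccccc1)(c1ccccc1)c1ccccc1 | starting material
8 | (E)-3-[3,5-bis(benzyloxy)phenyl]prop-2-enal | O=C/C=C/c1cc(OCc2ccccc2)cc(OCc2ccccc2)c1 | intermediate
9 | (6Z)-3,5-bis(benzyloxy)-6-{[4-(benzyloxy)phenyl]methylidene}cyclohexa-2,4-dien-1-one (o-quinone methide) | O=C1C=C(OCc2ccccc2)C=C(OCc2ccccc2)/C1=C/c1ccc(OCc2ccccc2)cc1 | intermediate
10 | (4S,5R)-6,8-bis(benzyloxy)-4-[3,5-bis(benzyloxy)phenyl]-5-[4-(benzyloxy)phenyl]-4,5-dihydro-1-benzoxepin-2(3H)-one | O=C1C[C@H](c2cc(OCc3ccccc3)cc(OCc3ccccc3)c2)[C@H](c2ccc(OCc3ccccc3)cc2)c2c(OCc3ccccc3)cc(OCc3ccccc3)cc2O1 | intermediate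
11 | (3S,4R)-4-[2,4-bis(benzyloxy)-6-hydroxyphenyl]-3-[3,5-bis(benzyloxy)phenyl]-4-[4-(benzyloxy)phenyl]-N-methoxy-N-methylbutanamide | CON(C)C(=O)C[C@H](c1cc(OCc2ccccc2)cc(OCc2ccccc2)c1)[C@H](c1ccc(OCc2ccccc2)cc1)c1c(O)cc(OCc2ccccc2)cc1OCc1ccccc1 | intermediate
12 | (3S,4R)-4-[2,4-bis(benzyloxy)-6-hydroxyphenyl]-3-[3,5-bis(benzyloxy)phenyl]-1,4-bis[4-(benzyloxy)phenyl]butan-1-one | O=C(c1ccc(OCc2ccccc2)cc1)C[C@H](c1cc(OCc2ccccc2)cc(OCc2ccccc2)c1)[C@H](c1ccc(OCc2ccccc2)cc1)c1c(O)cc(OCc2ccccc2)cc1OCc1ccccc1 | intermediate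
13 | 3,5-bis(benzyloxy)-2-{(1R,2S)-2-[3,5-bis(benzyloxy)phenyl]-1,4-bis[4-(benzyloxy)phenyl]-4-oxobutyl}phenyl trifluoromethanesulfonate | O=C(c1ccc(OCc2ccccc2)cc1)C[C@H](c1cc(OCc2ccccc2)cc(OCc2ccccc2)c1)[C@H](c1ccc(OCc2ccccc2)cc1)c1c(OS(=O)(=O)C(F)(F)F)cc(OCc2ccccc2)cc1OCc1ccccc1 | intermediate
14 | α-trifluoroacetyl derivative of 13 (CF3CO on the carbon between the ketone and the aryl-bearing carbon; 1,3-diketone, enolisable; the two stereocentres of 13 unchanged) | O=C(c1ccc(OCc2ccccc2)cc1)C(C(=O)C(F)(F)F)[C@H](c1cc(OCc2ccccc2)cc(OCc2ccccc2)c1)[C@H](c1ccc(OCc2ccccc2)cc1)c1c(OS(=O)(=O)C(F)(F)F)cc(OCc2ccccc2)cc1OCc1ccccc1 | intermediate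
15 | 3,5-bis(benzyloxy)-2-{(1R,2S)-2-[3,5-bis(benzyloxy)phenyl]-1,4-bis[4-(benzyloxy)phenyl]-3-diazo-4-oxobutyl}phenyl trifluoromethanesulfonate | O=C(c1ccc(OCc2ccccc2)cc1)C(=[N+]=[N-])[C@H](c1cc(OCc2ccccc2)cc(OCc2ccccc2)c1)[C@H](c1ccc(OCc2ccccc2)cc1)c1c(OS(=O)(=O)C(F)(F)F)cc(OCc2ccccc2)cc1OCc1ccccc1 | intermediate
16 | {(1S)-5,7-bis(benzyloxy)-2-[3,5-bis(benzyloxy)phenyl]-1-[4-(benzyloxy)phenyl]-1H-inden-3-yl}[4-(benzyloxy)phenyl]methanone | O=C(c1ccc(OCc2ccccc2)cc1)C1=C(c2cc(OCc3ccccc3)cc(OCc3ccccc3)c2)[C@H](c2ccc(OCc3ccccc3)cc2)c2c(OCc3ccccc3)cc(OCc3ccccc3)cc12 | intermediate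
17 | [(1S)-2-(3,5-dihydroxyphenyl)-5,7-dihydroxy-1-(4-hydroxyphenyl)-1H-inden-3-yl](4-hydroxyphenyl)methanone | O=C(c1ccc(O)cc1)C1=C(c2cc(O)cc(O)c2)[C@H](c2ccc(O)cc2)c2c(O)cc(O)cc12 | intermediate
18 | [(1R,2R,3R)-2-(3,5-dihydroxyphenyl)-4,6-dihydroxy-3-(4-hydroxyphenyl)-2,3-dihydro-1H-inden-1-yl](4-hydroxyphenyl)methanone | O=C(c1ccc(O)cc1)[C@H]1c2cc(O)cc(O)c2[C@@H](c2ccc(O)cc2)[C@H]1c1cc(O)cc(O)c1 | target

**Step count and risks**

Total steps: 10. Longest linear sequence: 9 (steps 1, 2, 3, 5, 6, 7, 8, 9, 10; step 4 is a one-step branch).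

Steps most likely to fail:

1. Step 9. The diazo ketone may lose N2 and undergo 1,2-hydrogen shift before oxidative addition, or the acidic indene C1–H of the product may racemise under the reaction conditions. The fallback sets out from 13 and returns at 16. Intramolecular palladium-catalysed α-arylation of the ketone enolate (Pd(OAc)2, XPhos, K3PO4, toluene, 90 °C) should close the same bond and give the saturated indanyl ketone F1, with its configuration at C1 being of no consequence. Silylation (Me3SiOTf, Et3N, CH2Cl2, 0 °C) should give the exocyclic trimethylsilyl enol ether F2. Saegusa–Ito dehydrogenation (Pd(OAc)2, MeCN, rt, no amine) should then give 16 by β-hydride elimination towards C2.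

2. Step 5. Enantiofacial control may be insufficient with this donor-stabilised quinone methide, or the homoenolate may be diverted to the azolium-enolate (4+2) pathway. The fallback sets out from 5 and 8 and returns at 10. The annulation is run with an achiral carbene (1,3-dimesitylimidazolium chloride, Cs2CO3, THF) to give the racemic cis lactone. The enantiomers are then separated by preparative chromatography on a chiral stationary phase; 10 is carried on and the enantiomeric (4R,5S)-benzoxepinone F3 is set aside.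

3. Step 10. The aryl ketone may be over-reduced, the tetrasubstituted alkene may saturate incompletely during global hydrogenolysis, or C1 may epimerise. The fallback sets out from 16 and returns at 18. Homogeneous hydrogenation with [Ir(cod)(PCy3)(py)]PF6 (H2, CH2Cl2, rt), which leaves benzyl ethers and the ketone alone, should give the all-cis hexabenzyl indanyl ketone F4. Non-reductive debenzylation (BCl3, pentamethylbenzene, CH2Cl2, −78 °C) should then give 18.

**Further compounds**

F1 | step 9 | {(1S,2R,3R)-4,6-bis(benzyloxy)-2-[3,5-bis(benzyloxy)phenyl]-3-[4-(benzyloxy)phenyl]-2,3-dihydro-1H-inden-1-yl}[4-(benzyloxy)phenyl]methanone | O=C(c1ccc(OCc2ccccc2)cc1)[C@@H]1c2cc(OCc3ccccc3)cc(OCc3ccccc3)c2[C@@H](c2ccc(OCc3ccccc3)cc2)[C@H]1c1cc(OCc2ccccc2)cc(OCc2ccccc2)c1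
F2 | step 9 | ({(2S,3R)-4,6-bis(benzyloxy)-2-[3,5-bis(benzyloxy)phenyl]-3-[4-(benzyloxy)phenyl]-2,3-dihydro-1H-inden-1-ylidene}[4-(benzyloxy)phenyl]methoxy)trimethylsilane (enol ether geometry not controlled) | C[Si](C)(C)OC(c1ccc(OCc2ccccc2)cc1)=C1c2cc(OCc3ccccc3)cc(OCc3ccccc3)c2[C@@H](c2ccc(OCc3ccccc3)cc2)[C@H]1c1cc(OCc2ccccc2)cc(OCc2ccccc2)c1
F3 | step 5 | (4R,5S)-6,8-bis(benzyloxy)-4-[3,5-bis(benzyloxy)phenyl]-5-[4-(benzyloxy)phenyl]-4,5-dihydro-1-benzoxepin-2(3H)-one | O=C1C[C@@H](c2cc(OCc3ccccc3)cc(OCc3ccccc3)c2)[C@@H](c2ccc(OCc3ccccc3)cc2)c2c(OCc3ccccc3)cc(OCc3ccccc3)cc2O1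
F4 | step 10 | {(1R,2R,3R)-4,6-bis(benzyloxy)-2-[3,5-bis(benzyloxy)phenyl]-3-[4-(benzyloxy)phenyl]-2,3-dihydro-1H-inden-1-yl}[4-(benzyloxy)phenyl]methanone | O=C(c1ccc(OCc2ccccc2)cc1)[C@H]1c2cc(OCc3ccccc3)cc(OCc3ccccc3)c2[C@@H](c2ccc(OCc3ccccc3)cc2)[C@H]1c1cc(OCc2ccccc2)cc(OCc2ccccc2)c1
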